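Late in the zeta run the monomer in chains stops climbing: it reads 52.0% at 12.0 min and 51.7% at 20.0 min. So your hunch that the longer time of dusk buys longer chains doesn't persuade me.

all flasks: pre-initiator 0.13 mM
- zeta: free monomer 6 mM; run made earlier
- gamma: free monomer 24 mM; run made earlier
- dusk: free monomer 12 mM; time 20 min
- autumn: free monomer 12 mM; time 12 min

| run | time / min | monomer in chains / % | free monomer / % |
|---|---|---|---|
| zeta | 2.50 | 31.6 | 68.7 |
| zeta | 8.00 | 50.6 | 49.1 |
| zeta | 12.0 | 52.0 | 48.1 |
| zeta | 20.0 | 51.7 | 48.3 |
| gamma | 1.50 | 20.1 | 80.4 |
| gamma | 4.00 | 42.7 | 57.4 |
| gamma | 8.00 | 50.0 | 50.0 |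
| gamma | 20.0 | 51.0 | 49.2 |

(each reading ± 0.3 percentage points)

- the average divides the monomer in chains by the number of chains begun, living and dead together
- the earlier runs do not show the number of chains; that part of a forecast is a guess

* which of the two ends with the longer chains by the average number of monomer units in a chain (chains begun, living or dead) ("neither" if they lie within 10%) (dusk / autumn / neither)
* average number of monomer units in a chain (chains begun, living or dead) at the end, dusk
* average number of monomer units in a chain (chains begun, living or dead) at the end, autumn

The gamma run ends at 51.0% from a charge of 24 mM, and the zeta run at 51.7% from 6 mM. The free monomer left is 11.8 mM in gamma and 2.90 mM in zeta, so what repeats is a fraction, not a concentration.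

I average the flat readings to 51.6%. That is the plateau fraction f, the share of the charged free monomer that stands in chains on the plateau with 0.13 mM of pre-initiator charged; the usual term is limiting conversion.

The runs don't show the number of chains, so I guess that each pre-initiator begins one. The length is then f·c(free monomer)/c(pre-initiator). With 12 mM and 0.13 mM I get 47.6, for dusk and for autumn.

The forecast gives 47.5 for dusk and 47.5 for autumn, so neither; that is near my figure, not equal to it. Its ground: “This is a fixed fraction, not a fixed free-monomer concentration”.

The simulation gives 47.3 for dusk and 47.2 for autumn, so neither.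

    free monomer + initiator → living end + monomer in chains (k = 13.8 L mol⁻¹ s⁻¹)
    free monomer + living end → monomer in chains + living end, rate k2*[living end]*[free monomer] (k = 113 L mol⁻¹ s⁻¹)
    pre-initiator → initiator (k = 0.00876 s⁻¹)
    living end → dead end (k = 0.0209 s⁻¹)

Dusk at 20.0 min holds 0.130 mM of dead end beside 2.86 × 10⁻⁶ mM of living end, and 0.13 mM of pre-initiator was charged, so the chains begun match the charge. Autumn at 12.0 min holds 0.130 mM of dead end, with 0.18% of its pre-initiator left. The neighbour of dusk charged with 30 mM of free monomer takes the same reckoning: f times that charge over 0.13 mM gives 119. That neighbour ends with 50.8% of its free monomer in chains and a length of 117.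

The readings are calculated for an exercise.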